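**Remark on numbering.** Briarane numbering of the target is used for every intermediate (C1 quaternary, C2–C9 round the ten-membered ring, C10 ring-fusion CH, ring A = C1, C10–C14, methyls C15/C16/C18/C20, lactone C17–C19). The face of ring A that carries the C15 methyl group is called β.

## Analysis of the target

The target (41) is a briarane: a cyclohexene (ring A) is trans-fused through C1 and C10 to a ten-membered carbocycle, and a γ-lactone (O–C7, C8, C17, C19) is fused across C7–C8. It has eight stereocentres: C1 (S, quaternary), C2 (R), C7 (S), C8 (S, fully substituted), C9 (R), C10 (S), C14 (S) and C17 (R). Six of them (C7, C8, C9, C10, C1, C2) are contiguous. On ring A the C15 methyl and the C9 branch are β, while H10, the C2 branch and the 14-acetoxy group are α. On the lactone the 8-OH, the C18 methyl and C6 are cis, so C6 and C9 are trans, and the C9–O/C8–O and C8–O/C7–O pairs are both anti. Sensitive features are the three secondary acetates, the tertiary β-hydroxyl of the lactone, the allylic acyloxy group at C7, the C9 oxygen (also γ to C19, so the lactone can migrate), and the (Z)-C5=C6 alkene. The difficulty lies in closing a strained medium ring next to two fully substituted carbons (C1, C8) without disturbing this array. The strategy rests on one feature: C3 and C4 are the only ring carbons of the ten-membered ring without a substituent or stereocentre. C4 is allylic to C5=C6, and C3 is α to C2, which as a ketone beside quaternary C1 can only be activated towards C3.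

## Retrosynthetic reasoning

**41 ⇒ 38 (functional groups only).** The last three operations are removal of the 8-O-silyl group (40), acetylation of O2 (39) and reduction of the C2 ketone 38. C2 is kept as a ketone until after ring closure because it is needed to acidify C3; its configuration is then set by a chiral reagent.

**38 ⇒ 37 (C3–S).** The phenylsulfonyl group in 37 is a removable activating group. It makes C3 a soft, doubly stabilised carbanion and is cleaved reductively next to the ketone.

**37 ⇒ 36 (C3–C4, key disconnection).** The ring is cut between the two unfunctionalised carbons. No permanent stereocentre is formed in the ring closure, and the nucleophile (β-keto sulfone) and electrophile (primary allylic bromide) are both reliable. The forward reaction must achieve C-alkylation in a 10-membered closure from seco compound 36.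

**36 ⇒ 26 + 29 (C4–C5 and C2–C3).** The bromide comes from the (Z)-alkenyl iodide by hydroxymethylation with retention, done late so that the electrophile never meets a strong nucleophile. The β-keto sulfone comes from aldehyde 28 and methyl phenyl sulfone (29). The acetates and the 8-O-silyl group are put on in between (31–34).

**26 ⇒ 24 (alkene geometry).** The (Z)-iodide is derived from the propynyl group of lactone 24 by anti hydrosilylation and iododesilylation. The geometry therefore comes from the mechanism and not from an olefination.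

**24 ⇒ 20 + 21 (O7–C19, C7 stereocentre, C6–C7).** The lactone closes from the γ-hydroxy acid. C7 is set by reagent-controlled reduction of ynone 22, which arises from addition of propyne (21) to the activated C7 carboxyl of 20.

**20 ⇒ 14 + 18 (C8–C9).** An aldol reaction joins ring A aldehyde 14 to dioxolanone 18. This single bond brings in C7, C8, C17, C18 and C19, regenerates C8 with retention and sets C9 under Felkin–Anh control.

**18 ⇒ 15.** Diethyl (S)-malate (15) supplies C8 with its oxygen. Anti methylation (16) sets C17.

**14 ⇒ 11 (C9–C10).** A [2,3] shift from the β-oxygen at C12 delivers C9 to C10 on the β face and places the alkene at C11=C12 (12, 13).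

**11 ⇒ 8.** Allylic alcohol 11 is the 1,3-transposition product of enone 8 (epoxide 9, then hydrazine).

**8 ⇒ 1.** The 14α-oxygen comes from the isopropenyl group of (S)-carvone (1) by oxidative rearrangement with retention (4 → 6). The quaternary C1 comes from two successive α′-alkylations (2–4), the methyl last so that it enters trans to the isopropenyl group.

## Alternatives that were turned down

**Alternative 1:** The medium ring is hidden in a bicyclo[2.2.0]hexane. A triplet [2+2] photocycloaddition of a ring A enone with a cyclobutene gives the cis-anti-cis photoadduct A1, and thermolysis then opens the fused cyclobutanes to a cyclodecadiene.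
- For: two C–C bonds and the quaternary C1 form in one step, and no entropically costly medium-ring closure is needed. On bond economy in the ring-forming event it is stronger than the chosen route.
- Against: the ring expansion fixes the alkene positions by the cyclobutane framework. The (Z)-C5=C6 alkene with C16, the C8 tertiary alcohol with the C17–C19 unit, the lactone and the C11=C12 alkene with C20 would all still have to be built on a mobile ten-membered ring, where facial control is hard to predict. Head-to-head versus head-to-tail and exo/endo selectivity of the photoaddition are further open points.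
- Comparison: the chosen route gives up the two-bond step but fixes every permanent stereocentre on rigid or acyclic intermediates before the ring is closed.

**Alternative 2:** Ring A is cut at C13–C14. A proline enamine of a C12 ketone attacks a C14 aldehyde in a 6-enolendo aldol to give ketol A2.
- For: metal-free, catalyst-controlled formation of C14. On cost and mildness of the stereocontrolling step it is at least as good as the chosen route.
- Against: it solves only ring A, which carvone already delivers with C14 and C1 in a few steps. The acyclic substrate must already hold quaternary C1, C10 and C2. The enamine can form towards C11 or C13. The C12 ketone must later become the C11=C12 alkene. The ten-membered ring, the lactone and C7–C9 remain unsolved.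
- Comparison: more steps for the easy part of the molecule and no answer to the hard part.

**Alternative 3:** The ring is cut at C6–C7. An alkenylchromium from a (Z)-vinyl iodide adds to a C7 aldehyde (CrCl2/NiCl2) and the alkoxide closes the lactone, giving A3.
- For: a chemoselective closure that tolerates acetates, builds the lactone in the same step and ends one deprotection from the target. On end-game step economy it is clearly stronger (no sulfone removal, ketone reduction or late acetylation).
- Against: the C7 stereocentre would be created during the macrocyclisation under substrate control in a flexible transition state. The aldehyde sits on the fully substituted, silyloxy-bearing C8 and is very hindered. C2 with its acetate would have to be set on an open chain beforehand.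
- Comparison: the chosen route pays about four extra steps after ring closure. In return C7 is set beforehand by a chiral catalyst, and the ring closes where the stereochemical and regiochemical outcome leaves no trace.

Key step: step 29

## Route

Assumption: compounds 2 and 3 are carried as C1 epimer mixtures (trans major, shown), and 30 and 37 as mixtures at C2 and C3. All of these centres are removed or re-set later.

**Step 1**
Reactants: 1 (S)-carvone
Product: 2 6-(hydroxymethyl)carvone (C1-hydroxymethyl, epimers, trans to isopropenyl major)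
Conditions: LiN(iPr)2, THF, −78 °C; CH2O (gas, from paraformaldehyde)
Reagents that add atoms: formaldehyde, C=O
Why: The kinetic cross-conjugated lithium enolate (α′ deprotonation) adds to monomeric formaldehyde (aldol hydroxymethylation); the new centre is re-enolised in step 3, so its configuration does not matter.

**Step 2**
Reactants: 2 6-(hydroxymethyl)carvone
Product: 3 TBS ether of 2
Conditions: TBSCl, imidazole, DMF, 0 °C to rt
Reagents that add atoms: tert-butyldimethylsilyl chloride, CC(C)(C)[Si](C)(C)Cl
Why: Standard silylation of a primary alcohol; it blocks retro-aldol loss of formaldehyde and carries C2 as a protected carbinol through the basic steps.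

**Step 3**
Reactants: 3 TBS ether
Product: 4 (5R,6R)-6-[(TBS-oxy)methyl]-2,6-dimethyl-5-(prop-1-en-2-yl)cyclohex-2-en-1-one (new methyl trans to isopropenyl)
Conditions: LiN(iPr)2, THF, −78 °C; MeI, DMPU, −78 to −40 °C
Reagents that add atoms: iodomethane, CI
Why: Enolate alkylation; the neighbouring isopropenyl group turns pseudoaxial to avoid allylic strain and shields one face, so iodomethane should enter trans to it, which sets quaternary C1 (15β-methyl, C2 α and cis to the future C14 oxygen).

**Step 4**
Reactants: 4 methylated ketone
Product: 6 14α-acetate (isopropenyl replaced by OAc), via α-methoxy hydroperoxide 5 (not isolated)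
Conditions: O3, CH2Cl2/MeOH, −78 °C; then Ac2O, Et3N, DMAP, 0 °C to rt
Reagents that add atoms: ozone, [O-][O+]=O; methanol, CO
Why: Ozone cleaves the electron-rich isopropenyl alkene in preference to the enone and methanol traps the carbonyl oxide as 5; acylation triggers the Criegee rearrangement, in which the secondary ring carbon migrates to oxygen with retention, so the carvone stereocentre becomes C14 with its α-oxygen.

**Step 5**
Reactants: 6 acetate
Product: 7 14α-alcohol
Conditions: K2CO3, MeOH, 0 °C
Reagents that add atoms: none
Why: Transesterification of the secondary acetate, which would not survive the organolithium steps ahead; quaternary C1 rules out β-elimination.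

**Step 6**
Reactants: 7 alcohol
Product: 8 ring A enone (C10 ketone, C11=C12, 14α-OTBS, C1 with 15β-methyl and α-CH2OTBS)
Conditions: TBSOTf, 2,6-lutidine, CH2Cl2, −78 °C
Reagents that add atoms: tert-butyldimethylsilyl triflate, CC(C)(C)[Si](C)(C)OS(=O)(=O)C(F)(F)F
Why: Silyl triflate silylation of a hindered secondary alcohol at low temperature, where the enone is not enolised.

**Step 7**
Reactants: 8 enone
Product: 9 11β,12β-epoxy ketone
Conditions: t-BuOOH, Triton B (cat.), THF, 0 °C to rt
Reagents that add atoms: tert-butyl hydroperoxide, CC(C)(C)OO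
Why: Weitz–Scheffer nucleophilic epoxidation; the peroxide anion adds axially to C12 anti to the 14α-silyloxy group (the same 1,3-relationship that directs epoxidation of carvone), which should give the β-epoxide.

**Step 8**
Reactants: 9 epoxy ketone
Product: 11 allylic alcohol (C10=C11, 12β-OH), via epoxy hydrazone 10 (not isolated)
Conditions: N2H4·H2O, AcOH (cat.), MeOH, 0 °C to rt
Reagents that add atoms: none
Why: Wharton transposition: hydrazone 10 opens the oxirane to an alkenyl diazene that loses N2; the alkene moves to C10=C11 and the C12–O bond, hence the β configuration of the alcohol, is untouched.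

**Step 9**
Reactants: 11 allylic alcohol
Product: 12 tributylstannylmethyl ether of 11
Conditions: KH, 18-crown-6 (cat.), THF, 0 °C; Bu3SnCH2I
Reagents that add atoms: tributyl(iodomethyl)stannane, CCCC[Sn](CCCC)(CCCC)CI
Why: Williamson etherification of the potassium alkoxide with the iodomethylstannane.

**Step 10**
Reactants: 12 stannylmethyl ether
Product: 13 homoallylic alcohol (10β-CH2OH = C9, C11=C12)
Conditions: n-BuLi, THF, −78 °C
Reagents that add atoms: none
Why: Still variant of the [2,3]-Wittig rearrangement: tin–lithium exchange gives the α-alkoxymethyllithium, which shifts suprafacially from the β-oxygen at C12 to C10; this forms C9–C10 on the β face (cis to C15, H10 α) and returns the alkene to C11=C12.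

**Step 11**
Reactants: 13 homoallylic alcohol
Product: 14 ring A aldehyde (C9 = CHO)
Conditions: Dess–Martin periodinane, NaHCO3, CH2Cl2, 0 °C
Reagents that add atoms: none
Why: Buffered Dess–Martin oxidation does not epimerise C10; the β,γ-unsaturated aldehyde is used at once so that it does not move into conjugation.

**Step 12**
Reactants: 15 diethyl (S)-malate
Product: 16 diethyl (2S,3R)-3-methylmalate
Conditions: LiN(iPr)2 (2.2 equiv), THF, −78 to −20 °C; MeI, −78 to 0 °C
Reagents that add atoms: iodomethane, CI
Why: Fráter–Seebach alkylation: the chelated dilithium alkoxide–enolate is methylated anti to the alkoxide, which sets C17 (R) beside the future C8 carbinol.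

**Step 13**
Reactants: 16 diethyl 3-methylmalate
Product: 17 (2S,3R)-3-methylmalic acid
Conditions: KOH, H2O/EtOH, rt; then HCl
Reagents that add atoms: potassium hydroxide, [K+].[OH-]
Why: Saponification of both esters under mild conditions that leave the two stereocentres alone.

**Step 14**
Reactants: 17 3-methylmalic acid
Product: 18 (2R)-2-[(2S,4S)-2-tert-butyl-5-oxo-1,3-dioxolan-4-yl]propanoic acid (cis-dioxolanone)
Conditions: t-BuCHO, TsOH (cat.), H2SO4 (cat.), pentane, reflux, water separator
Reagents that add atoms: pivalaldehyde, CC(C)(C)C=O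
Why: Acetalisation of the α-hydroxy acid unit (self-regeneration of stereocentres); the five-membered dioxolanone is preferred over the six-membered alternative, and the cis isomer is the thermodynamic product.

**Step 15**
Reactants: 18 dioxolanone acid; 14 ring A aldehyde
Product: 20 aldol adduct (C8–C9 bond, 9-OTBS, spiro-dioxolanone at C8, C19 acid), via silyl ester 19 (not isolated)
Conditions: LiN(SiMe3)2 (2.2 equiv), THF, −78 °C; 14; TBSOTf, −78 to −40 °C; aqueous work-up at pH 5
Reagents that add atoms: tert-butyldimethylsilyl triflate, CC(C)(C)[Si](C)(C)OS(=O)(=O)C(F)(F)F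
Why: Aldol addition of the dioxolanone enolate (the acid is masked as its lithium salt): the aldehyde should be attacked on the enolate face anti to tert-butyl, which returns C8 with retention, and on its Felkin–Anh face with quaternary C1 as the large group, which gives (9R). Both preferences fit one chair Zimmerman–Traxler array with the ring A residue equatorial. The silyl triflate traps the aldolate before retro-aldol or lactonisation onto C19, and silyl ester 19 hydrolyses on work-up.

**Step 16**
Reactants: 20 aldol adduct; 21 propyne
Product: 22 ynone acid (C7 ketone with C6≡C5–C16, free 8-OH, C19 acid)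
Conditions: 21, n-BuLi, THF, −78 °C; then 20, −78 °C; AcOH quench
Reagents that add atoms: none
Why: Acetylide addition to a lactone carbonyl: the acylal carbonyl C7 is the only electrophile (carboxylate and silyl ethers are inert); the tetrahedral adduct persists at −78 °C and on protonation collapses to the ynone with loss of pivalaldehyde, which frees the tertiary 8-OH.

**Step 17**
Reactants: 22 ynone acid
Product: 24 propynyl lactone (7S; O7–C19 closed), via γ-hydroxy acid 23 (not isolated)
Conditions: RuCl[(R,R)-TsDPEN](p-cymene) (cat.), HCO2H/Et3N (5:2), CH2Cl2, rt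
Reagents that add atoms: none
Why: Noyori asymmetric transfer hydrogenation of an alkynyl ketone, where the catalyst decides the face; with the alkyne in the place an aryl group normally takes, the (R,R) catalyst should give (7S). Hydroxy acid 23 closes to the five-membered lactone in the acidic medium, and O7 is the only free oxygen that can do so.

**Step 18**
Reactants: 24 propynyl lactone
Product: 25 (Z)-alkenylsilane (SiEt3 on C5, cis to C7)
Conditions: Et3SiH, [Cp*Ru(MeCN)3]PF6 (cat.), CH2Cl2, 0 °C to rt
Reagents that add atoms: triethylsilane, CC[SiH](CC)CC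
Why: Ruthenium-catalysed trans-hydrosilylation of an internal alkyne: H and Si add anti, and silicon should go to C5, the methyl-bearing carbon distal to the propargylic oxygen, so that it lies cis to C7.

**Step 19**
Reactants: 25 alkenylsilane
Product: 26 (Z)-alkenyl iodide (I on C5, cis to C7)
Conditions: N-iodosuccinimide, 2,6-lutidine, (CF3)2CHOH, 0 °C
Reagents that add atoms: N-iodosuccinimide, O=C1CCC(=O)N1I
Why: Iododesilylation by ipso attack of iodonium on the vinylsilane proceeds with retention, so iodine takes the place that C4 will need.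

**Step 20**
Reactants: 26 alkenyl iodide
Product: 27 primary alcohol (C2–OH free; 9- and 14-OTBS kept)
Conditions: HF·pyridine, pyridine, THF, 0 °C
Reagents that add atoms: none
Why: Buffered fluoride cleaves the primary silyl ether much faster than the two hindered secondary ones; O9 must stay protected because a free 9-OH would form a lactol with the C2 aldehyde.

**Step 21**
Reactants: 27 primary alcohol
Product: 28 C2 aldehyde
Conditions: Dess–Martin periodinane, NaHCO3, CH2Cl2, rt
Reagents that add atoms: none
Why: Dess–Martin oxidation of the neopentyl primary alcohol to a non-enolisable aldehyde; the tertiary 8-OH is inert.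

**Step 22**
Reactants: 28 aldehyde; 29 methyl phenyl sulfone
Product: 30 β-hydroxy sulfone (C2 epimers)
Conditions: 29, n-BuLi (2.5 equiv each), THF, −78 °C; then 28, −78 °C
Reagents that add atoms: none
Why: 1,2-Addition of the α-sulfonyl carbanion to the aldehyde is far faster at −78 °C than attack on the lactone; one equivalent is spent on the 8-OH. The C2 carbinol mixture is removed in step 23.

**Step 23**
Reactants: 30 β-hydroxy sulfone
Product: 31 β-keto sulfone
Conditions: Dess–Martin periodinane, CH2Cl2, rt
Reagents that add atoms: none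
Why: Dess–Martin oxidation gives the β-keto sulfone; with C1 quaternary, C3 is its only acidic position.

**Step 24**
Reactants: 31 β-keto sulfone
Product: 32 triol (9-OH, 14-OH, 8-OH)
Conditions: HF (aq.), MeCN, rt
Reagents that add atoms: none
Why: Acidic fluoride removes the two secondary silyl ethers; the β-keto sulfone, lactone and alkenyl iodide are stable to it.

**Step 25**
Reactants: 32 triol
Product: 33 9,14-diacetate (8-OH free)
Conditions: Ac2O, pyridine, DMAP (cat.), CH2Cl2, 0 °C to rt
Reagents that add atoms: acetic anhydride, CC(=O)OC(C)=O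
Why: Acetylation of the two secondary alcohols; the tertiary 8-OH does not react under these conditions, and any hemiketal between O9 and C2 is drained through the open form.

**Step 26**
Reactants: 33 diacetate
Product: 34 8-O-trimethylsilyl ether
Conditions: TMSOTf, 2,6-lutidine, CH2Cl2, −78 °C; NaHCO3 work-up
Reagents that add atoms: trimethylsilyl triflate, C[Si](C)(C)OS(=O)(=O)C(F)(F)F
Why: Silyl triflate silylation of the tertiary alcohol; it keeps O8 from attacking C4 (a six-membered ether) in step 29 and from shifting the 9-acetate under base.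

**Step 27**
Reactants: 34 silyl ether
Product: 35 (Z)-allylic alcohol (C4–OH)
Conditions: Bu3SnCH2OH, Pd(PPh3)4 (cat.), 1,4-dioxane, 80 °C
Reagents that add atoms: (tributylstannyl)methanol, CCCC[Sn](CCCC)(CCCC)CO
Why: Migita–Kosugi–Stille coupling of the alkenyl iodide with the hydroxymethylstannane goes with retention, which puts C4 cis to C7 and completes the (Z)-alkene.

**Step 28**
Reactants: 35 allylic alcohol
Product: 36 seco (Z)-allylic bromide with lactone, 9,14-diacetate, 8-OTMS and C2 β-keto sulfone
Conditions: CBr4, PPh3, 2,6-lutidine, CH2Cl2, 0 °C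
Reagents that add atoms: carbon tetrabromide, BrC(Br)(Br)Br
Why: Appel bromination of the primary allylic alcohol under buffered conditions, by SN2 at C4 without allylic shift.

**Step 29**
Reactants: 36 seco allylic bromide
Product: 37 cyclised C2 ketone with phenylsulfonyl on C3 (C3 epimers)
Conditions: Cs2CO3 (3 equiv), MeCN, 50 °C, slow addition of 36 to a final 1 mM
Reagents that add atoms: none
Why: Cs2CO3 deprotonates C3, the only carbon flanked by the C2 ketone and the sulfone, and the soft carbanion displaces bromide at the primary allylic C4 by SN2, forming C3–C4. The closest known reaction type is the intramolecular alkylation of sulfone-stabilised carbanions by allylic halides, as used to close carbocyclic macrocycles. The ten-membered ring closes in the 10-exo-tet mode. C3 becomes a stereocentre that is not controlled and need not be, because step 30 removes the sulfone. The step needs C- over O-alkylation (soft doubly stabilised anion, soft allylic bromide), SN2 over SN2′ (C4 is primary and open, C6 is flanked by C7) and ring closure over oligomerisation (high dilution). Direct substitution leaves the Z geometry of C5=C6 untouched, and that alkene, the trans arrangement of C2 and C9 on ring A and the trans arrangement of C6 and C9 on the lactone already turn the chain ends towards each other. The 8-O-silyl group excludes the competing six-membered ether, and the acetates survive carbonate in an aprotic solvent.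

**Step 30**
Reactants: 37 cyclised keto sulfone
Product: 38 C2 ketone (C3 = CH2)
Conditions: SmI2, THF/MeOH, −78 °C
Reagents that add atoms: none
Why: Single-electron reduction of the α-sulfonyl ketone expels sulfinate and the samarium enolate is protonated by methanol; alkenes, acetates and the lactone are not reduced, and the C3 stereocentre disappears.

**Step 31**
Reactants: 38 ketone
Product: 39 (2R)-alcohol
Conditions: (S)-2-methyl-CBS-oxazaborolidine, catecholborane, toluene, −78 to −40 °C
Reagents that add atoms: none
Why: Corey–Bakshi–Shibata reduction: with quaternary C1 as the large and C3H2 as the small substituent, the (S)-oxazaborolidine should deliver hydride to give (2R); catecholborane at low temperature leaves the alkenes alone.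

**Step 32**
Reactants: 39 alcohol
Product: 40 2,9,14-triacetate 8-O-trimethylsilyl ether
Conditions: Ac2O, DMAP, pyridine, CH2Cl2, rt
Reagents that add atoms: acetic anhydride, CC(=O)OC(C)=O
Why: DMAP-catalysed acetylation of the hindered secondary 2-OH; O8 is protected.

**Step 33**
Reactants: 40 silyl ether
Product: 41 target
Conditions: HF·pyridine, THF, 0 °C
Reagents that add atoms: none
Why: Mild fluoride cleavage of the tertiary trimethylsilyl ether; acetates and lactone are untouched.

## Compound list

1 | (S)-carvone | CC1=CC[C@@H](CC1=O)C(C)=C | starting material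
2 | 6-(hydroxymethyl)carvone (trans major) | CC1=CC[C@@H]([C@@H](CO)C1=O)C(C)=C | intermediate
3 | 6-[(TBS-oxy)methyl]carvone | CC1=CC[C@@H]([C@@H](CO[Si](C)(C)C(C)(C)C)C1=O)C(C)=C | intermediate
4 | (5R,6R)-6-[(TBS-oxy)methyl]-2,6-dimethyl-5-(prop-1-en-2-yl)cyclohex-2-en-1-one | CC1=CC[C@@H]([C@](C)(CO[Si](C)(C)C(C)(C)C)C1=O)C(C)=C | intermediate
5 | α-methoxy hydroperoxide from ozonolysis of 4 | CC1=CC[C@@H]([C@](C)(CO[Si](C)(C)C(C)(C)C)C1=O)C(C)(OC)OO | intermediate (not isolated)
6 | 14α-acetoxy enone | CC1=CC[C@@H]([C@](C)(CO[Si](C)(C)C(C)(C)C)C1=O)OC(C)=O | intermediate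
7 | 14α-hydroxy enone | CC1=CC[C@@H]([C@](C)(CO[Si](C)(C)C(C)(C)C)C1=O)O | intermediate
8 | ring A enone, 14α-OTBS, C1 with 15β-methyl and α-CH2OTBS | CC1=CC[C@@H]([C@](C)(CO[Si](C)(C)C(C)(C)C)C1=O)O[Si](C)(C)C(C)(C)C | intermediate
9 | 11β,12β-epoxy C10 ketone | C[C@]12O[C@H]1C[C@H](O[Si](C)(C)C(C)(C)C)[C@](C)(CO[Si](C)(C)C(C)(C)C)C2=O | intermediate
10 | hydrazone of 9 | C[C@]12O[C@H]1C[C@H](O[Si](C)(C)C(C)(C)C)[C@](C)(CO[Si](C)(C)C(C)(C)C)C2=NN | intermediate (not isolated)
11 | allylic alcohol, C10=C11, 12β-OH | CC1=C[C@@](C)(CO[Si](C)(C)C(C)(C)C)[C@@H](O[Si](C)(C)C(C)(C)C)C[C@@H]1O | intermediate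
12 | 12β-O-(tributylstannyl)methyl ether of 11 | CC1=C[C@@](C)(CO[Si](C)(C)C(C)(C)C)[C@@H](O[Si](C)(C)C(C)(C)C)C[C@@H]1OC[Sn](CCCC)(CCCC)CCCC | intermediate
13 | homoallylic alcohol, 10β-CH2OH, C11=C12 | CC(C)(C)[Si](C)(C)O[C@H]1CC=C(C)[C@H](CO)[C@@]1(C)CO[Si](C)(C)C(C)(C)C | intermediate
14 | ring A aldehyde (C9 = CHO) | CC(C)(C)[Si](C)(C)O[C@H]1CC=C(C)[C@H](C=O)[C@@]1(C)CO[Si](C)(C)C(C)(C)C | intermediate
15 | diethyl (S)-malate | CCOC(=O)C[C@H](O)C(=O)OCC | starting material
16 | diethyl (2S,3R)-3-methylmalate | CCOC(=O)[C@H](C)[C@H](O)C(=O)OCC | intermediate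
17 | (2S,3R)-3-methylmalic acid | OC(=O)[C@H](C)[C@H](O)C(O)=O | intermediate
18 | (2R)-2-[(2S,4S)-2-tert-butyl-5-oxo-1,3-dioxolan-4-yl]propanoic acid | OC(=O)[C@H](C)[C@@H]1O[C@H](C(C)(C)C)OC1=O | intermediate
19 | TBS ester of 20 | CC(C)(C)[Si](C)(C)O[C@H]1CC=C(C)[C@H]([C@@H](O[Si](C)(C)C(C)(C)C)[C@]2(O[C@H](C(C)(C)C)OC2=O)[C@@H](C)C(=O)O[Si](C)(C)C(C)(C)C)[C@@]1(C)CO[Si](C)(C)C(C)(C)C | intermediate (not isolated)
20 | aldol adduct: 9-OTBS, C8 spiro-dioxolanone, C19 acid | CC(C)(C)[Si](C)(C)O[C@H]1CC=C(C)[C@H]([C@@H](O[Si](C)(C)C(C)(C)C)[C@]2(O[C@H](C(C)(C)C)OC2=O)[C@@H](C)C(O)=O)[C@@]1(C)CO[Si](C)(C)C(C)(C)C | intermediate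
21 | propyne | CC#C | starting material
22 | ynone acid: C7 propynyl ketone, 8-OH, C19 acid | CC(C)(C)[Si](C)(C)O[C@H]1CC=C(C)[C@H]([C@@H](O[Si](C)(C)C(C)(C)C)[C@@](O)(C(=O)C#CC)[C@@H](C)C(O)=O)[C@@]1(C)CO[Si](C)(C)C(C)(C)C | intermediate
23 | (7S)-γ-hydroxy acid | CC(C)(C)[Si](C)(C)O[C@H]1CC=C(C)[C@H]([C@@H](O[Si](C)(C)C(C)(C)C)[C@@](O)([C@@H](O)C#CC)[C@@H](C)C(O)=O)[C@@]1(C)CO[Si](C)(C)C(C)(C)C | intermediate (not isolated)
24 | propynyl γ-lactone (8-OH, 17-methyl and C6 cis) | CC(C)(C)[Si](C)(C)O[C@H]1CC=C(C)[C@H]([C@@H](O[Si](C)(C)C(C)(C)C)[C@@]2(O)[C@H](C#CC)OC(=O)[C@@H]2C)[C@@]1(C)CO[Si](C)(C)C(C)(C)C | intermediate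
25 | (Z)-alkenylsilane, SiEt3 on C5 | CC(C)(C)[Si](C)(C)O[C@H]1CC=C(C)[C@H]([C@@H](O[Si](C)(C)C(C)(C)C)[C@@]2(O)[C@H](/C=C(/C)[Si](CC)(CC)CC)OC(=O)[C@@H]2C)[C@@]1(C)CO[Si](C)(C)C(C)(C)C | intermediate
26 | (Z)-alkenyl iodide, I on C5 | CC(C)(C)[Si](C)(C)O[C@H]1CC=C(C)[C@H]([C@@H](O[Si](C)(C)C(C)(C)C)[C@@]2(O)[C@H](/C=C(/C)I)OC(=O)[C@@H]2C)[C@@]1(C)CO[Si](C)(C)C(C)(C)C | intermediate
27 | C2 primary alcohol | CC(C)(C)[Si](C)(C)O[C@H]1CC=C(C)[C@H]([C@@H](O[Si](C)(C)C(C)(C)C)[C@@]2(O)[C@H](/C=C(/C)I)OC(=O)[C@@H]2C)[C@@]1(C)CO | intermediate
28 | C2 aldehyde | CC(C)(C)[Si](C)(C)O[C@H]1CC=C(C)[C@H]([C@@H](O[Si](C)(C)C(C)(C)C)[C@@]2(O)[C@H](/C=C(/C)I)OC(=O)[C@@H]2C)[C@@]1(C)C=O | intermediate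
29 | methyl phenyl sulfone | CS(=O)(=O)c1ccccc1 | starting material
30 | β-hydroxy sulfone (C2 epimers) | CC(C)(C)[Si](C)(C)O[C@H]1CC=C(C)[C@H]([C@@H](O[Si](C)(C)C(C)(C)C)[C@@]2(O)[C@H](/C=C(/C)I)OC(=O)[C@@H]2C)[C@@]1(C)C(O)CS(=O)(=O)c1ccccc1 | intermediate
31 | β-keto sulfone, 9,14-bis-OTBS | CC(C)(C)[Si](C)(C)O[C@H]1CC=C(C)[C@H]([C@@H](O[Si](C)(C)C(C)(C)C)[C@@]2(O)[C@H](/C=C(/C)I)OC(=O)[C@@H]2C)[C@@]1(C)C(=O)CS(=O)(=O)c1ccccc1 | intermediate
32 | β-keto sulfone triol | O[C@H]1CC=C(C)[C@H]([C@@H](O)[C@@]2(O)[C@H](/C=C(/C)I)OC(=O)[C@@H]2C)[C@@]1(C)C(=O)CS(=O)(=O)c1ccccc1 | intermediate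
33 | 9,14-diacetate, 8-OH | CC(=O)O[C@H]1CC=C(C)[C@H]([C@@H](OC(C)=O)[C@@]2(O)[C@H](/C=C(/C)I)OC(=O)[C@@H]2C)[C@@]1(C)C(=O)CS(=O)(=O)c1ccccc1 | intermediate
34 | 9,14-diacetate, 8-OTMS, alkenyl iodide | CC(=O)O[C@H]1CC=C(C)[C@H]([C@@H](OC(C)=O)[C@@]2(O[Si](C)(C)C)[C@H](/C=C(/C)I)OC(=O)[C@@H]2C)[C@@]1(C)C(=O)CS(=O)(=O)c1ccccc1 | intermediate
35 | (Z)-allylic alcohol | CC(=O)O[C@H]1CC=C(C)[C@H]([C@@H](OC(C)=O)[C@@]2(O[Si](C)(C)C)[C@H](/C=C(/C)CO)OC(=O)[C@@H]2C)[C@@]1(C)C(=O)CS(=O)(=O)c1ccccc1 | intermediate
36 | seco (Z)-allylic bromide (key-step precursor) | CC(=O)O[C@H]1CC=C(C)[C@H]([C@@H](OC(C)=O)[C@@]3(O[Si](C)(C)C)[C@H](/C=C(/C)CBr)OC(=O)[C@@H]3C)[C@@]1(C)C(=O)CS(=O)(=O)c1ccccc1 | intermediate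
37 | cyclised C2 ketone, 3-phenylsulfonyl (key-step product) | CC(=O)O[C@H]1CC=C(C)[C@@H]2[C@@H](OC(C)=O)[C@@]3(O[Si](C)(C)C)[C@H](/C=C(/C)CC(S(=O)(=O)c4ccccc4)C(=O)[C@@]12C)OC(=O)[C@@H]3C | intermediate
38 | C2 ketone | CC(=O)O[C@H]1CC=C(C)[C@@H]2[C@@H](OC(C)=O)[C@@]3(O[Si](C)(C)C)[C@H](/C=C(/C)CCC(=O)[C@@]12C)OC(=O)[C@@H]3C | intermediate
39 | (2R)-alcohol | CC(=O)O[C@H]1CC=C(C)[C@@H]2[C@@H](OC(C)=O)[C@@]3(O[Si](C)(C)C)[C@H](/C=C(/C)CC[C@@H](O)[C@@]12C)OC(=O)[C@@H]3C | intermediate
40 | 8-O-trimethylsilyl derivative of the target | CC(=O)O[C@H]1CC=C(C)[C@@H]2[C@@H](OC(C)=O)[C@@]3(O[Si](C)(C)C)[C@H](/C=C(/C)CC[C@@H](OC(C)=O)[C@@]12C)OC(=O)[C@@H]3C | intermediate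
41 | target | CC(=O)O[C@H]1CC=C(C)[C@@H]2[C@@H](OC(C)=O)[C@@]3(O)[C@H](/C=C(/C)CC[C@@H](OC(C)=O)[C@@]12C)OC(=O)[C@@H]3C | target

## Step count and least certain steps

Total step count: 33. Longest linear sequence: 30 (steps 1–11 and 15–33); steps 12–14 make the malate fragment.

**Step 29 (key step).** The most likely failure is intermolecular alkylation (dimers, oligomers) or O-alkylation of the enolate, because the ten-membered transition state is strained by the two fully substituted carbons beside the ring fusion. Fallback: from allylic alcohol 35, acylation with methyl chloroformate and pyridine gives the allyl methyl carbonate F1. Ionisation with zerovalent palladium (Pd2(dba)3, dppe, THF, 65 °C, high dilution) gives a π-allyl complex, and the methoxide released deprotonates C3. Tsuji–Trost attack of the β-keto sulfone at the less hindered terminus C4 then closes the ring and returns to 37. The ring size allows only the Z alkene, which should hold the allyl unit in the matching geometry.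

**Step 15.** Both partners are congested. Proton transfer from the acidic, allylic C10–H of 14 to the enolate, retro-aldol before silylation, or erosion of the Felkin preference could lower yield and selectivity at C9. Fallback: from 18, double silylation (LiN(SiMe3)2, Me3SiCl) gives the silyl ketene acetal silyl ester F2. A BF3·OEt2-mediated Mukaiyama aldol with 14 at −78 °C, which is non-basic and has an open transition state but the same facial preferences, gives the 9-hydroxy acid F3 after work-up. Immediate silylation with TBSOTf and 2,6-lutidine (silyl ester hydrolysed on work-up) returns to 20.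

**Step 8.** Condensation of hydrazine with a ketone that lies between two fully substituted carbons may be slow, and nucleophilic opening of the epoxide by hydrazine could then compete. Fallback: from 9, NaBH4/CeCl3·7H2O in MeOH gives the epoxy alcohol F4 (C10 epimers). Cp2TiCl (from Cp2TiCl2 and Zn, THF, rt) opens the oxirane homolytically at C11. A second equivalent of the trivalent titanium reagent traps the radical, and β-elimination of the C10 titanium alkoxide gives 11 with the same 12β-OH.

**Step 18.** Delivery of silicon to C6 instead of C5 (wrong regiochemistry), or catalyst inhibition by the free 8-OH, would spoil the geometry-defining step. Fallback: from 22, esterification (Me3SiCHN2, MeOH/toluene) gives the ynone methyl ester F5. Transfer hydrogenation with the same (R,R) catalyst in 2-propanol under neutral conditions gives the propargylic alcohol methyl ester F6, which does not lactonise spontaneously. Hydrosilylation under the conditions of step 18, now directed by the free propargylic hydroxyl, gives the alkenylsilane hydroxy ester F7. Lactonisation (PPTS, toluene, 60 °C) returns to 25.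

**Step 31.** Poor facial selectivity or slow reduction is possible, because the ketone is flanked by quaternary C1 inside a medium ring whose conformation may override the catalyst. Fallback: from 38, NaBH4/CeCl3·7H2O in MeOH at −40 °C gives 39 together with the (2S)-alcohol F8. The two are separated by chromatography, and F8 is re-oxidised with Dess–Martin periodinane to 38 and recycled.

## Further compounds

F1 | step 29 | allyl methyl carbonate of 35 | CC(=O)O[C@H]1CC=C(C)[C@H]([C@@H](OC(C)=O)[C@@]3(O[Si](C)(C)C)[C@H](/C=C(/C)COC(=O)OC)OC(=O)[C@@H]3C)[C@@]1(C)C(=O)CS(=O)(=O)c1ccccc1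
F2 | step 15 | trimethylsilyl (2R)-2-[(2S)-2-tert-butyl-5-(trimethylsilyloxy)-1,3-dioxol-4-yl]propanoate | C[C@@H](C(=O)O[Si](C)(C)C)C1=C(O[Si](C)(C)C)O[C@@H](C(C)(C)C)O1
F3 | step 15 | 9-hydroxy aldol acid (20 without the 9-O-silyl group) | CC(C)(C)[Si](C)(C)O[C@H]1CC=C(C)[C@H]([C@@H](O)[C@]2(O[C@H](C(C)(C)C)OC2=O)[C@@H](C)C(O)=O)[C@@]1(C)CO[Si](C)(C)C(C)(C)C
F4 | step 8 | 11β,12β-epoxy C10 alcohol (C10 epimers) | C[C@]12O[C@H]1C[C@H](O[Si](C)(C)C(C)(C)C)[C@](C)(CO[Si](C)(C)C(C)(C)C)C2O
F5 | step 18 | methyl ester of ynone acid 22 | CC(C)(C)[Si](C)(C)O[C@H]1CC=C(C)[C@H]([C@@H](O[Si](C)(C)C(C)(C)C)[C@@](O)(C(=O)C#CC)[C@@H](C)C(=O)OC)[C@@]1(C)CO[Si](C)(C)C(C)(C)C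
F6 | step 18 | (7S)-propargylic alcohol methyl ester | CC(C)(C)[Si](C)(C)O[C@H]1CC=C(C)[C@H]([C@@H](O[Si](C)(C)C(C)(C)C)[C@@](O)([C@@H](O)C#CC)[C@@H](C)C(=O)OC)[C@@]1(C)CO[Si](C)(C)C(C)(C)C
F7 | step 18 | (Z)-alkenylsilane hydroxy methyl ester | CC(C)(C)[Si](C)(C)O[C@H]1CC=C(C)[C@H]([C@@H](O[Si](C)(C)C(C)(C)C)[C@@](O)([C@@H](O)/C=C(/C)[Si](CC)(CC)CC)[C@@H](C)C(=O)OC)[C@@]1(C)CO[Si](C)(C)C(C)(C)C
F8 | step 31 | (2S)-alcohol, C2 epimer of 39 | CC(=O)O[C@H]1CC=C(C)[C@@H]2[C@@H](OC(C)=O)[C@@]3(O[Si](C)(C)C)[C@H](/C=C(/C)CC[C@H](O)[C@@]12C)OC(=O)[C@@H]3C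
A1 | alternative 1 | cis-anti-cis enone–cyclobutene photoadduct with bicyclo[2.2.0]hexane | CC(C)(C)[Si](C)(C)O[C@H]1CCC(=O)[C@]23[C@@H]4[C@H]5OC(C)(C)O[C@H]5[C@@H]4[C@@]2(C)CC[C@@H](O[Si](C)(C)C(C)(C)C)[C@@]13C
A2 | alternative 2 | ring A ketol from the proline aldol | O[C@H]1CC(=O)C(C)[C@H](COCc2ccccc2)[C@@]1(C)[C@H](OCc2ccc(OC)cc2)CCO[Si](C)(C)C(C)(C)C
A3 | alternative 3 | 8-O-triethylsilyl derivative of the target | CC(=O)O[C@H]1CC=C(C)[C@@H]2[C@@H](OC(C)=O)[C@@]3(O[Si](CC)(CC)CC)[C@H](/C=C(/C)CC[C@@H](OC(C)=O)[C@@]12C)OC(=O)[C@@H]3C
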